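The route rests on disconnecting the C5'–CH3 bond of the saturated ring B with allylic transposition: the C5'(H)(CH3) stereocentre flanking the exocyclic C6'=C7' alkene is the imprint of an anti-SN2' methyl transfer onto the ring CH of a 6,6-dimethylcyclohexenyl carbinol. One copper-mediated operation forms the C5'–CH3 bond, sets (5'S) by 1,3-chirality transfer and delivers the E exocyclic alkene. Its precursor is the picolinate of an (S)-allylic alcohol bearing a CH2OTBS arm, reached by Shapiro coupling, oxidation and CBS reduction. The product is grown to a C20 tetraenyl iodide and joined at C15–C15' to anhydroretinol (ring A half) by Heck alkenylation.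

Key step: step 6

Numbering: carotenoid numbering is used; unprimed atoms lie in the half with the cyclohex-2-enylidene ring (ring A), primed atoms in the half with the saturated ring (ring B).
Assumption: phosphonate 17 is treated as a purchasable reagent; otherwise it is one Arbuzov step from ethyl (E)-4-bromo-2-methylbut-2-enoate and triethyl phosphite.
Handling: compounds 16 to 25 are polyenes and are kept under argon in dim light.

Step 1
Reactants: 1 2,2-dimethylcyclohexanone; 2 2,4,6-triisopropylbenzenesulfonohydrazide
Product: 3 (E)-N'-(2,2-dimethylcyclohexylidene)-2,4,6-triisopropylbenzenesulfonohydrazide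
Conditions: MeOH, cat. conc. HCl, rt
Reagents that add atoms: 2,4,6-triisopropylbenzenesulfonohydrazide (2), CC(C)c1cc(C(C)C)c(S(=O)(=O)NN)c(C(C)C)c1
Why: Acid-catalysed hydrazone condensation, in which the sulfonamide nitrogen should settle anti to the quaternary carbon and therefore syn to the only α-CH2 group, as the Shapiro reaction of step 2 requires.

Step 2
Reactants: 3 (E)-N'-(2,2-dimethylcyclohexylidene)-2,4,6-triisopropylbenzenesulfonohydrazide; 4 2-[(tert-butyldimethylsilyl)oxy]acetaldehyde
Product: 6 rac-2-[(tert-butyldimethylsilyl)oxy]-1-(6,6-dimethylcyclohex-1-en-1-yl)ethan-1-ol, via alkenyllithium 5 (not isolated)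
Conditions: n-BuLi (2.2 equiv), THF, −78 → 0 °C; then 4, −78 °C; NH4Cl quench at −78 °C
Reagents that add atoms: 2-[(tert-butyldimethylsilyl)oxy]acetaldehyde (4), CC(C)(C)[Si](C)(C)OCC=O
Why: Shapiro reaction, in which double deprotonation (N–H, then the syn α-CH2) and loss of sulfinate and N2 give the alkenyllithium regiospecifically because the other α-carbon is quaternary, followed by 1,2-addition to the aldehyde; the cold quench avoids silyl migration in the alkoxide.

Step 3
Reactants: 6 rac-2-[(tert-butyldimethylsilyl)oxy]-1-(6,6-dimethylcyclohex-1-en-1-yl)ethan-1-ol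
Product: 7 2-[(tert-butyldimethylsilyl)oxy]-1-(6,6-dimethylcyclohex-1-en-1-yl)ethan-1-one
Conditions: Dess–Martin periodinane, NaHCO3, CH2Cl2, 0 °C → rt
Reagents that add atoms: none
Why: Dess–Martin oxidation of a secondary allylic alcohol under buffered, non-basic conditions that leave the silyl ether and the trisubstituted alkene untouched.

Step 4
Reactants: 7 2-[(tert-butyldimethylsilyl)oxy]-1-(6,6-dimethylcyclohex-1-en-1-yl)ethan-1-one
Product: 8 (1S)-2-[(tert-butyldimethylsilyl)oxy]-1-(6,6-dimethylcyclohex-1-en-1-yl)ethan-1-ol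
Conditions: (S)-1-methyl-3,3-diphenyltetrahydro-1H,3H-pyrrolo[1,2-c][1,3,2]oxazaborole (20 mol %), BH3·SMe2, THF, −30 °C; MeOH quench
Reagents that add atoms: none
Why: Corey–Bakshi–Shibata reduction, in which the cyclohexenyl group flanked by the quaternary carbon acts as the large substituent, so the (S)-catalyst should deliver hydride to the face that gives the (S)-carbinol (the descriptor follows from CH2OTBS outranking the alkenyl carbon).

Step 5
Reactants: 8 (1S)-2-[(tert-butyldimethylsilyl)oxy]-1-(6,6-dimethylcyclohex-1-en-1-yl)ethan-1-ol; 9 pyridine-2-carboxylic acid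
Product: 10 (1S)-2-[(tert-butyldimethylsilyl)oxy]-1-(6,6-dimethylcyclohex-1-en-1-yl)ethyl pyridine-2-carboxylate
Conditions: N,N'-dicyclohexylcarbodiimide, 4-(dimethylamino)pyridine, CH2Cl2, rt
Reagents that add atoms: pyridine-2-carboxylic acid (9), OC(=O)c1ccccn1
Why: Steglich esterification acylates the hindered secondary alcohol at oxygen, so the configuration at C7' is retained.

Step 6
Reactants: 10 (1S)-2-[(tert-butyldimethylsilyl)oxy]-1-(6,6-dimethylcyclohex-1-en-1-yl)ethyl pyridine-2-carboxylate; 11 methylmagnesium bromide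
Product: 12 tert-butyl(dimethyl){(2E)-2-[(6S)-2,2,6-trimethylcyclohexylidene]ethoxy}silane
Conditions: MeMgBr (3 equiv), CuBr·SMe2 (30 mol %), THF, −40 → 0 °C; NH4Cl quench
Reagents that add atoms: methylmagnesium bromide (11), C[Mg]Br
Why: Chelation of magnesium by the pyridine nitrogen and the ester carbonyl activates the picolinate, and the methylcopper species formed from MeMgBr and CuBr·SMe2 (monovalent copper) adds oxidatively at the ring carbon C5' on the face opposite the C7'–O bond to give a trivalent σ-allylcopper that collapses by reductive elimination with C5'–CH3 bond formation. The closest known reaction type is the copper-catalysed anti-SN2' substitution of secondary allylic picolinates by Grignard reagents with 1,3-chirality transfer. No ring is closed. The C5' stereocentre is controlled by the (S)-configured C7' carbinol: in the reacting conformer the C7'–O bond stands perpendicular to the C5'=C6' plane and the CH2OTBS arm lies syn to C5'–H, because the alternative presses it against the C1' gem-dimethyl group, so anti attack should give (5'S) and the E C6'=C7' alkene together. The step needs γ over α regioselectivity and anti over syn facial selectivity; these are secured by the unhindered ring CH at C5', by the shielding of C7' through the fully substituted C6' and the quaternary C1', and by the chelating leaving group.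

Step 7
Reactants: 12 tert-butyl(dimethyl){(2E)-2-[(6S)-2,2,6-trimethylcyclohexylidene]ethoxy}silane
Product: 13 (2E)-2-[(6S)-2,2,6-trimethylcyclohexylidene]ethan-1-ol
Conditions: Bu4NF, THF, 0 °C → rt
Reagents that add atoms: none
Why: Fluoride-mediated desilylation driven by Si–F bond formation, under conditions inert to the allylic stereocentre and the exocyclic alkene.

Step 8
Reactants: 13 (2E)-2-[(6S)-2,2,6-trimethylcyclohexylidene]ethan-1-ol
Product: 14 (2E)-2-[(6S)-2,2,6-trimethylcyclohexylidene]acetaldehyde
Conditions: MnO2 (excess), CH2Cl2, rt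
Reagents that add atoms: none
Why: MnO2 oxidation of a primary allylic alcohol on the neutral oxide surface, which should leave the γ-stereocentre C5' and the E alkene unchanged; the volatile enal is used at once.

Step 9
Reactants: 14 (2E)-2-[(6S)-2,2,6-trimethylcyclohexylidene]acetaldehyde; 15 2-(triphenylphosphoranylidene)propanal
Product: 16 (2E,4E)-2-methyl-4-[(6S)-2,2,6-trimethylcyclohexylidene]but-2-enal
Conditions: toluene, 80 °C
Reagents that add atoms: 2-(triphenylphosphoranylidene)propanal (15), CC(C=O)=P(c1ccccc1)(c1ccccc1)c1ccccc1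
Why: Wittig olefination with a formyl-stabilised ylide should give the E α-methyl enal directly under neutral conditions, and the α-branched, more conjugated product is less electrophilic than 14, so a second homologation is not expected.

Step 10
Reactants: 16 (2E,4E)-2-methyl-4-[(6S)-2,2,6-trimethylcyclohexylidene]but-2-enal; 17 ethyl (2E)-4-(diethoxyphosphoryl)-2-methylbut-2-enoate
Product: 18 ethyl (2E,4E,6E,8E)-2,6-dimethyl-8-[(6S)-2,2,6-trimethylcyclohexylidene]octa-2,4,6-trienoate
Conditions: 17 (1.5 equiv), LiN(SiMe3)2 (1.4 equiv), THF, −78 °C; then 16, −78 → 0 °C; NH4Cl quench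
Reagents that add atoms: ethyl (2E)-4-(diethoxyphosphoryl)-2-methylbut-2-enoate (17), CCOC(=O)/C(C)=C/CP(=O)(OCC)OCC
Why: Horner–Wadsworth–Emmons olefination with a vinylogous phosphonate, whose preformed lithium salt attacks through the carbon next to phosphorus and eliminates phosphate to give the E C10'=C11' alkene, installing C11' to C14' with the C13' methyl group in one step.

Step 11
Reactants: 18 ethyl (2E,4E,6E,8E)-2,6-dimethyl-8-[(6S)-2,2,6-trimethylcyclohexylidene]octa-2,4,6-trienoate
Product: 19 (2E,4E,6E,8E)-2,6-dimethyl-8-[(6S)-2,2,6-trimethylcyclohexylidene]octa-2,4,6-trien-1-ol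
Conditions: i-Bu2AlH (2.5 equiv), CH2Cl2, −78 °C; aq. potassium sodium tartrate
Reagents that add atoms: none
Why: 1,2-Reduction of the conjugated ester by the aluminium hydride stops at the allylic alcohol, and no other reducible group is present.

Step 12
Reactants: 19 (2E,4E,6E,8E)-2,6-dimethyl-8-[(6S)-2,2,6-trimethylcyclohexylidene]octa-2,4,6-trien-1-ol
Product: 20 (2E,4E,6E,8E)-2,6-dimethyl-8-[(6S)-2,2,6-trimethylcyclohexylidene]octa-2,4,6-trienal
Conditions: MnO2 (excess), CH2Cl2, rt, dark
Reagents that add atoms: none
Why: MnO2 oxidation is selective for the allylic polyenol and should give the polyenal without over-oxidation or double-bond isomerisation.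

Step 13
Reactants: 20 (2E,4E,6E,8E)-2,6-dimethyl-8-[(6S)-2,2,6-trimethylcyclohexylidene]octa-2,4,6-trienal; 21 iodoform
Product: 22 (1E,3E,5E,7E,9E)-1-iodo-3,7-dimethyl-9-[(6S)-2,2,6-trimethylcyclohexylidene]nona-1,3,5,7-tetraene
Conditions: CrCl2 (8 equiv), CHI3 (2.5 equiv), THF/1,4-dioxane, 0 °C → rt, dark
Reagents that add atoms: iodoform (21), IC(I)I
Why: Takai olefination, in which the geminal dichromium reagent formed from CHI3 and divalent chromium adds to the aldehyde and eliminates to the E 1-iodoalkene, a reaction that is dependable for α-methyl enals and tolerates polyenes.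

Step 14
Reactants: 23 all-trans-retinol
Product: 24 anhydroretinol, (6E)-6-[(2E,4E,6E)-3,7-dimethylnona-2,4,6,8-tetraen-1-ylidene]-1,5,5-trimethylcyclohex-1-ene
Conditions: p-toluenesulfonic acid monohydrate (2 mol %), toluene, rt, dark; NaHCO3 quench; filtration through basic Al2O3
Reagents that add atoms: none
Why: Acid-catalysed dehydration with retro rearrangement, in which ionisation at C15 gives the pentaenyl cation that loses the C4 proton to afford the thermodynamically favoured all-E retro-pentaene with a terminal C14=C15 vinyl group.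

Step 15
Reactants: 22 (1E,3E,5E,7E,9E)-1-iodo-3,7-dimethyl-9-[(6S)-2,2,6-trimethylcyclohexylidene]nona-1,3,5,7-tetraene; 24 anhydroretinol
Product: 25 (6E,6'E,5'S)-4,5'-retro-β,β-carotene (all-E), the target
Conditions: 22 (1 equiv), 24 (2.5 equiv), Pd(OAc)2 (10 mol %), Ag2CO3 (1.2 equiv), DMF, rt, dark, argon
Reagents that add atoms: anhydroretinol (24), CC1=CCCC(C)(C)\C1=C/C=C(C)/C=C/C=C(C)/C=C
Why: Heck alkenylation of a 1,3-diene terminus, in which the iodide adds oxidatively to zerovalent palladium formed from Pd(OAc)2, the alkenylpalladium inserts at the unsubstituted C15, and β-hydride elimination from C15 restores conjugation as the E C14=C15 alkene, while the silver salt scavenges iodide so that the coupling runs at room temperature away from the C5' centre.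

Compound list
1 | 2,2-dimethylcyclohexanone | CC1(C)CCCCC1=O | starting material
2 | 2,4,6-triisopropylbenzenesulfonohydrazide | CC(C)c1cc(C(C)C)c(S(=O)(=O)NN)c(C(C)C)c1 | starting material
3 | (E)-N'-(2,2-dimethylcyclohexylidene)-2,4,6-triisopropylbenzenesulfonohydrazide | CC1(C)CCCC/C1=N\NS(=O)(=O)c1c(C(C)C)cc(C(C)C)cc1C(C)C | intermediate
4 | 2-[(tert-butyldimethylsilyl)oxy]acetaldehyde | CC(C)(C)[Si](C)(C)OCC=O | starting material
5 | (6,6-dimethylcyclohex-1-en-1-yl)lithium | [Li]C1=CCCCC1(C)C | intermediate
6 | rac-2-[(tert-butyldimethylsilyl)oxy]-1-(6,6-dimethylcyclohex-1-en-1-yl)ethan-1-ol | CC1(C)CCCC=C1C(O)CO[Si](C)(C)C(C)(C)C | intermediate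
7 | 2-[(tert-butyldimethylsilyl)oxy]-1-(6,6-dimethylcyclohex-1-en-1-yl)ethan-1-one | CC1(C)CCCC=C1C(=O)CO[Si](C)(C)C(C)(C)C | intermediate
8 | (1S)-2-[(tert-butyldimethylsilyl)oxy]-1-(6,6-dimethylcyclohex-1-en-1-yl)ethan-1-ol | CC1(C)CCCC=C1[C@H](O)CO[Si](C)(C)C(C)(C)C | intermediate
9 | pyridine-2-carboxylic acid | OC(=O)c1ccccn1 | starting material
10 | (1S)-2-[(tert-butyldimethylsilyl)oxy]-1-(6,6-dimethylcyclohex-1-en-1-yl)ethyl pyridine-2-carboxylate | CC1(C)CCCC=C1[C@H](OC(=O)c1ccccn1)CO[Si](C)(C)C(C)(C)C | intermediate
11 | methylmagnesium bromide | C[Mg]Br | starting material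
12 | tert-butyl(dimethyl){(2E)-2-[(6S)-2,2,6-trimethylcyclohexylidene]ethoxy}silane | CC(C)(C)[Si](C)(C)OC/C=C1\[C@@H](C)CCCC1(C)C | intermediate
13 | (2E)-2-[(6S)-2,2,6-trimethylcyclohexylidene]ethan-1-ol | OC/C=C1\[C@@H](C)CCCC1(C)C | intermediate
14 | (2E)-2-[(6S)-2,2,6-trimethylcyclohexylidene]acetaldehyde | O=C/C=C1\[C@@H](C)CCCC1(C)C | intermediate
15 | 2-(triphenylphosphoranylidene)propanal | CC(C=O)=P(c1ccccc1)(c1ccccc1)c1ccccc1 | starting material
16 | (2E,4E)-2-methyl-4-[(6S)-2,2,6-trimethylcyclohexylidene]but-2-enal | O=C/C(C)=C/C=C1\[C@@H](C)CCCC1(C)C | intermediate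
17 | ethyl (2E)-4-(diethoxyphosphoryl)-2-methylbut-2-enoate | CCOC(=O)/C(C)=C/CP(=O)(OCC)OCC | starting material
18 | ethyl (2E,4E,6E,8E)-2,6-dimethyl-8-[(6S)-2,2,6-trimethylcyclohexylidene]octa-2,4,6-trienoate | CCOC(=O)/C(C)=C/C=C/C(C)=C/C=C1\[C@@H](C)CCCC1(C)C | intermediate
19 | (2E,4E,6E,8E)-2,6-dimethyl-8-[(6S)-2,2,6-trimethylcyclohexylidene]octa-2,4,6-trien-1-ol | OC/C(C)=C/C=C/C(C)=C/C=C1\[C@@H](C)CCCC1(C)C | intermediate
20 | (2E,4E,6E,8E)-2,6-dimethyl-8-[(6S)-2,2,6-trimethylcyclohexylidene]octa-2,4,6-trienal | O=C/C(C)=C/C=C/C(C)=C/C=C1\[C@@H](C)CCCC1(C)C | intermediate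
21 | iodoform | IC(I)I | starting material
22 | (1E,3E,5E,7E,9E)-1-iodo-3,7-dimethyl-9-[(6S)-2,2,6-trimethylcyclohexylidene]nona-1,3,5,7-tetraene | I/C=C/C(C)=C/C=C/C(C)=C/C=C1\[C@@H](C)CCCC1(C)C | intermediate
23 | all-trans-retinol | CC1=C(C(C)(C)CCC1)/C=C/C(C)=C/C=C/C(C)=C/CO | starting material
24 | anhydroretinol, (6E)-6-[(2E,4E,6E)-3,7-dimethylnona-2,4,6,8-tetraen-1-ylidene]-1,5,5-trimethylcyclohex-1-ene | CC1=CCCC(C)(C)\C1=C/C=C(C)/C=C/C=C(C)/C=C | intermediate
25 | (6E,6'E,5'S)-4,5'-retro-β,β-carotene (all-E) | CC1=CCCC(C)(C)\C1=C/C=C(C)/C=C/C=C(C)/C=C/C=C/C(C)=C/C=C/C(C)=C/C=C1\[C@@H](C)CCCC1(C)C | target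

Total step count: 15. Longest linear sequence: 14 steps (steps 1 to 13 and step 15, from 2,2-dimethylcyclohexanone); step 14 is a one-step side branch from retinol.

Steps most likely to fail

Step 6. The substitution may lose regio- or facial control (attack at C7', syn attack, or reaction through the conformer that leads to the Z alkene), or the Grignard reagent may attack the ester carbonyl and return 8. The fallback keeps the same bond construction but delivers the methyl group intramolecularly and syn from the enantiomeric carbinol. It sets out from ketone 7, which is reduced with the (R)-configured oxazaborolidine and BH3·SMe2 to (1R)-2-[(tert-butyldimethylsilyl)oxy]-1-(6,6-dimethylcyclohex-1-en-1-yl)ethan-1-ol F1. Phenyl isocyanate and 4-(dimethylamino)pyridine convert it into (1R)-2-[(tert-butyldimethylsilyl)oxy]-1-(6,6-dimethylcyclohex-1-en-1-yl)ethyl N-phenylcarbamate F2. Deprotonation of the carbamate with MeLi, complexation with CuI and addition of a second equivalent of MeLi (THF, −78 °C → rt) give a nitrogen-bound methylcopper species that transfers methyl to C5' on the face of the leaving group (carbamate-directed syn-SN2' substitution). From the (R)-carbinol, syn delivery should give the same (5'S,E) product, so the fallback comes back to the route at 12.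

Step 15. After insertion the palladium sits on a polyenyl chain and may migrate before β-hydride elimination, and E/Z scrambling, homocoupling of the iodide or decay of the labile pentaene may compete. The fallback separates functionalisation of the vinyl group from the carbon–carbon coupling. It sets out from anhydroretinol 24, which undergoes cross-metathesis with 4,4,5,5-tetramethyl-2-vinyl-1,3,2-dioxaborolane (second-generation Grubbs catalyst, CH2Cl2, 40 °C) at its only monosubstituted alkene to give 2-[(1E,3E,5E,7E)-3,7-dimethyl-9-[(1E)-2,6,6-trimethylcyclohex-2-en-1-ylidene]nona-1,3,5,7-tetraen-1-yl]-4,4,5,5-tetramethyl-1,3,2-dioxaborolane F3. Suzuki–Miyaura coupling of this boronate with iodide 22 (Pd(PPh3)4, K3PO4, THF/H2O, rt) forms the C15–C15' bond with retention of both alkene geometries and comes back to the route at 25.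

Step 4. Enantioface discrimination may be insufficient for a ketone flanked by a twisted alkenyl group and a silyloxymethyl group, and the enantiomeric purity reached here caps that of every later compound. The fallback replaces asymmetric reduction by kinetic resolution. It sets out from racemic alcohol 6 (step 3 is then skipped), which is subjected to Sharpless kinetic resolution with Ti(OiPr)4, L-(+)-diisopropyl tartrate and t-BuOOH (0.6 equiv) over 4 Å molecular sieves in CH2Cl2 at −20 °C. By the usual face-selection rule the (R)-enantiomer should be the fast one and is consumed as (1S)-2-[(tert-butyldimethylsilyl)oxy]-1-[(1S,6S)-2,2-dimethyl-7-oxabicyclo[4.1.0]heptan-1-yl]ethan-1-ol F4. The unreacted (S)-enantiomer is recovered, so the fallback comes back to the route at 8.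

Further compounds
F1 | step 6 | (1R)-2-[(tert-butyldimethylsilyl)oxy]-1-(6,6-dimethylcyclohex-1-en-1-yl)ethan-1-ol | CC1(C)CCCC=C1[C@@H](O)CO[Si](C)(C)C(C)(C)C
F2 | step 6 | (1R)-2-[(tert-butyldimethylsilyl)oxy]-1-(6,6-dimethylcyclohex-1-en-1-yl)ethyl N-phenylcarbamate | CC1(C)CCCC=C1[C@@H](OC(=O)Nc1ccccc1)CO[Si](C)(C)C(C)(C)C
F3 | step 15 | 2-[(1E,3E,5E,7E)-3,7-dimethyl-9-[(1E)-2,6,6-trimethylcyclohex-2-en-1-ylidene]nona-1,3,5,7-tetraen-1-yl]-4,4,5,5-tetramethyl-1,3,2-dioxaborolane | CC1=CCCC(C)(C)\C1=C/C=C(C)/C=C/C=C(C)/C=C/B1OC(C)(C)C(C)(C)O1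
F4 | step 4 | (1S)-2-[(tert-butyldimethylsilyl)oxy]-1-[(1S,6S)-2,2-dimethyl-7-oxabicyclo[4.1.0]heptan-1-yl]ethan-1-ol | CC1(C)CCC[C@@H]2O[C@]12[C@@H](O)CO[Si](C)(C)C(C)(C)C
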